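The 2,2-dimethyl-2H-pyran ring fused to ring B at C3'/C4' is disconnected to an aryl 1,1-dimethylpropargyl ether on O4' of an otherwise complete flavonol, assembled by Claisen–Schmidt condensation and Algar–Flynn–Oyamada oxidation. Heating triggers a propargyl Claisen shift to C3', the only hydrogen-bearing ortho carbon of O4' (C5' is oxygenated), then a 1,5-hydrogen shift and oxa-6π closure. The same heating moves the 7-O-prenyl group to C8 with allyl inversion, so one operation closes the last ring and installs the 1,1-dimethylallyl group. The precursor is a 3-hydroxyflavone carrying 5- and 5'-MOM ethers, the 7-prenyl ether, the 2'-prenyl group and the 4'-propargyl ether.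

Key step: step 8

Remark on the chemistry: the target has no stereocentre and no stereogenic double bond, so it is achiral and no stereocontrol is required. Configuration is specified only for intermediates 12, 14 and 17 (14 is racemic, one enantiomer drawn).

Step 1
Reactants: 1 2',4',6'-trihydroxyacetophenone; 2 prenyl bromide
Product: 3 1-[2,6-dihydroxy-4-(3-methylbut-2-enyloxy)phenyl]ethanone
Conditions: K2CO3 (1.0 equiv), acetone, reflux
Reagents that add atoms: prenyl bromide, CC(C)=CCBr
Why: Williamson etherification; the 4-OH is the most acidic and the only hydroxyl not chelated to the ketone, so with one equivalent of weak base in acetone O-alkylation at O4 should dominate over C-alkylation.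

Step 2
Reactants: 3 1-[2,6-dihydroxy-4-(3-methylbut-2-enyloxy)phenyl]ethanone; 4 chloromethyl methyl ether (MOMCl)
Product: 5 1-[2-hydroxy-6-(methoxymethoxy)-4-(3-methylbut-2-enyloxy)phenyl]ethanone
Conditions: MOMCl (1.1 equiv), DIPEA, CH2Cl2, 0 °C
Reagents that add atoms: chloromethyl methyl ether, COCCl
Why: MOM protection of a phenol; 3 is symmetric, so either hydroxyl gives the same product, and the remaining hydroxyl, then held in a single strong hydrogen bond to the ketone, should resist a second alkylation.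

Step 3
Reactants: 6 2-bromo-4,5-dihydroxybenzaldehyde; 7 tributyl(3-methylbut-2-enyl)stannane
Product: 8 4,5-dihydroxy-2-(3-methylbut-2-enyl)benzaldehyde
Conditions: Pd(PPh3)4 (5 mol %), DMF, 90 °C, Ar
Reagents that add atoms: tributyl(3-methylbut-2-enyl)stannane, CCCC[Sn](CCCC)(CCCC)CC=C(C)C
Why: Stille cross-coupling; oxidative addition is activated by the ortho formyl group, and reductive elimination from the prenylpalladium complex at the unsubstituted terminus should give the linear prenyl arene under neutral conditions that tolerate free phenols.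

Step 4
Reactants: 8 4,5-dihydroxy-2-(3-methylbut-2-enyl)benzaldehyde; 9 3-chloro-3-methylbut-1-yne
Product: 10 5-hydroxy-4-(2-methylbut-3-yn-2-yloxy)-2-(3-methylbut-2-enyl)benzaldehyde
Conditions: K2CO3 (1.05 equiv), KI (cat.), CuI (cat.), DMF, 50 °C
Reagents that add atoms: 3-chloro-3-methylbut-1-yne, C#CC(C)(C)Cl
Why: Copper-assisted O-alkylation of a phenoxide with a tertiary propargylic chloride; one equivalent of carbonate deprotonates only the 4-OH, which is para to the aldehyde and the more acidic hydroxyl, so the ether should form at O4.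

Step 5
Reactants: 10 5-hydroxy-4-(2-methylbut-3-yn-2-yloxy)-2-(3-methylbut-2-enyl)benzaldehyde; 4 chloromethyl methyl ether (MOMCl)
Product: 11 5-(methoxymethoxy)-4-(2-methylbut-3-yn-2-yloxy)-2-(3-methylbut-2-enyl)benzaldehyde
Conditions: MOMCl, DIPEA, CH2Cl2, 0 °C → rt
Reagents that add atoms: chloromethyl methyl ether, COCCl
Why: MOM protection of the only remaining phenol, which keeps the B ring non-ionised in the two basic steps that follow.

Step 6
Reactants: 5 1-[2-hydroxy-6-(methoxymethoxy)-4-(3-methylbut-2-enyloxy)phenyl]ethanone; 11 5-(methoxymethoxy)-4-(2-methylbut-3-yn-2-yloxy)-2-(3-methylbut-2-enyl)benzaldehyde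
Product: 12 (E)-2'-hydroxychalcone from 5 and 11
Conditions: KOH (50 % aq., excess), EtOH, rt
Reagents that add atoms: none
Why: Claisen–Schmidt condensation; the methyl ketone enolate adds to the non-enolisable aldehyde and E1cB dehydration should give the thermodynamically preferred E-enone, while the ethers, the alkyne and the alkenes are inert to hydroxide.

Step 7
Reactants: 12 (E)-2'-hydroxychalcone; 13 hydrogen peroxide
Product: 15 3-hydroxy-5-(methoxymethoxy)-7-(3-methylbut-2-enyloxy)-2-[5-(methoxymethoxy)-4-(2-methylbut-3-yn-2-yloxy)-2-(3-methylbut-2-enyl)phenyl]chromen-4-one, via trans-dihydroflavonol 14 (not isolated)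
Conditions: 30 % H2O2, aq. NaOH, MeOH, 0 °C → rt
Reagents that add atoms: hydrogen peroxide, OO
Why: Algar–Flynn–Oyamada oxidation; hydroperoxide attacks the enone, the 2'-phenoxide closes the pyranone ring to give 14, and alkaline peroxide dehydrogenates 14 to the flavonol, while isolated alkenes, the alkyne and the ethers do not react with the nucleophilic oxidant.

Step 8
Reactants: 15 3-hydroxy-5-(methoxymethoxy)-7-(3-methylbut-2-enyloxy)-2-[5-(methoxymethoxy)-4-(2-methylbut-3-yn-2-yloxy)-2-(3-methylbut-2-enyl)phenyl]chromen-4-one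
Product: 19 3,7-dihydroxy-5-(methoxymethoxy)-8-(2-methylbut-3-en-2-yl)-2-[8-(methoxymethoxy)-2,2-dimethyl-5-(3-methylbut-2-enyl)-2H-chromen-6-yl]chromen-4-one, via allenylphenol 16 (not isolated), via ortho-quinone methide 17 (not isolated), via pyranoflavonol prenyl ether 18 (not isolated)
Conditions: PhNEt2, 190–200 °C, sealed tube, Ar
Reagents that add atoms: none
Why: This is the thermal aryl propargyl ether Claisen rearrangement, the classical chromene annulation: the 4'-O-CMe2-C≡CH unit undergoes a [3,3] shift to C3', the dienone enolises to allenylphenol 16, and a 1,5-hydrogen shift gives the Z-configured ortho-quinone methide 17. The pyran ring is then closed by oxa-6π electrocyclisation (O4' to the CMe2 carbon), which gives 18. C3' is the only ortho carbon of O4' that carries hydrogen (C5' bears OMOM, and a shift there can only revert), so the ring can fuse only at C3'/C4' next to the 2'-prenyl group. Under the same conditions the 7-O-prenyl ether of 18 undergoes an aromatic Claisen rearrangement with allyl inversion, which places the 1,1-dimethylallyl group on carbon and frees the 7-OH; C8 should be preferred over C6 because the 5-oxygen is a non-chelating MOM ether, so both the bond fixation of the benzopyranone (C7–C8 double-bond character) and the bulk at C5 direct the shift to C8. No stereocentre is formed. Heating is stopped once 18 is consumed, to limit the abnormal Claisen isomerisation of the 1,1-dimethylallyl group next to the new 7-OH.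

Step 9
Reactants: 19 3,7-dihydroxy-5-(methoxymethoxy)-8-(2-methylbut-3-en-2-yl)-2-[8-(methoxymethoxy)-2,2-dimethyl-5-(3-methylbut-2-enyl)-2H-chromen-6-yl]chromen-4-one
Product: 20 broussoflavonol D
Conditions: HCl (1.25 M in MeOH), MeOH, rt → 40 °C
Reagents that add atoms: none
Why: Acid-catalysed transacetalisation of the two aryl MOM ethers to methanol; the dilute acid and low temperature should leave the prenyl, 1,1-dimethylallyl and chromene double bonds untouched.

Compound list

1 | 2',4',6'-trihydroxyacetophenone | CC(=O)c1c(O)cc(O)cc1O | starting material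
2 | prenyl bromide (1-bromo-3-methylbut-2-ene) | CC(C)=CCBr | starting material
3 | 1-[2,6-dihydroxy-4-(3-methylbut-2-enyloxy)phenyl]ethanone | CC(=O)c1c(O)cc(OCC=C(C)C)cc1O | intermediate
4 | chloromethyl methyl ether (MOMCl) | COCCl | starting material
5 | 1-[2-hydroxy-6-(methoxymethoxy)-4-(3-methylbut-2-enyloxy)phenyl]ethanone | CC(=O)c1c(O)cc(OCC=C(C)C)cc1OCOC | intermediate
6 | 2-bromo-4,5-dihydroxybenzaldehyde | O=Cc1cc(O)c(O)cc1Br | starting material
7 | tributyl(3-methylbut-2-enyl)stannane | CCCC[Sn](CCCC)(CCCC)CC=C(C)C | starting material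
8 | 4,5-dihydroxy-2-(3-methylbut-2-enyl)benzaldehyde | O=Cc1cc(O)c(O)cc1CC=C(C)C | intermediate
9 | 3-chloro-3-methylbut-1-yne | C#CC(C)(C)Cl | starting material
10 | 5-hydroxy-4-(2-methylbut-3-yn-2-yloxy)-2-(3-methylbut-2-enyl)benzaldehyde | O=Cc1cc(O)c(OC(C)(C)C#C)cc1CC=C(C)C | intermediate
11 | 5-(methoxymethoxy)-4-(2-methylbut-3-yn-2-yloxy)-2-(3-methylbut-2-enyl)benzaldehyde | O=Cc1cc(OCOC)c(OC(C)(C)C#C)cc1CC=C(C)C | intermediate
12 | (E)-1-[2-hydroxy-6-(methoxymethoxy)-4-(3-methylbut-2-enyloxy)phenyl]-3-[5-(methoxymethoxy)-4-(2-methylbut-3-yn-2-yloxy)-2-(3-methylbut-2-enyl)phenyl]prop-2-en-1-one | COCOc1cc(OCC=C(C)C)cc(O)c1C(=O)/C=C/c1cc(OCOC)c(OC(C)(C)C#C)cc1CC=C(C)C | intermediate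
13 | hydrogen peroxide | OO | starting material
14 | trans-3-hydroxy-5-(methoxymethoxy)-2-[5-(methoxymethoxy)-4-(2-methylbut-3-yn-2-yloxy)-2-(3-methylbut-2-enyl)phenyl]-7-(3-methylbut-2-enyloxy)chroman-4-one (racemic, 2R,3R enantiomer drawn) | O=C1c2c(OCOC)cc(OCC=C(C)C)cc2O[C@H](c2cc(OCOC)c(OC(C)(C)C#C)cc2CC=C(C)C)[C@H]1O | intermediate (not isolated)
15 | 3-hydroxy-5-(methoxymethoxy)-2-[5-(methoxymethoxy)-4-(2-methylbut-3-yn-2-yloxy)-2-(3-methylbut-2-enyl)phenyl]-7-(3-methylbut-2-enyloxy)-4H-chromen-4-one | COCOc1cc(OCC=C(C)C)cc2oc(-c3cc(OCOC)c(OC(C)(C)C#C)cc3CC=C(C)C)c(O)c(=O)c12 | intermediate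
16 | 3-hydroxy-2-[4-hydroxy-5-(methoxymethoxy)-3-(3-methylbuta-1,2-dienyl)-2-(3-methylbut-2-enyl)phenyl]-5-(methoxymethoxy)-7-(3-methylbut-2-enyloxy)-4H-chromen-4-one | COCOc1cc(OCC=C(C)C)cc2oc(-c3cc(OCOC)c(O)c(C=C=C(C)C)c3CC=C(C)C)c(O)c(=O)c12 | intermediate (not isolated)
17 | ortho-quinone methide of 16: ring B as a cyclohexadienone with C4'=O and a Z-configured exocyclic C3'=CH–CH=CMe2 unit, the rest as in 15 | O=C1C(OCOC)=CC(c2oc3cc(OCC=C(C)C)cc(OCOC)c3c(=O)c2O)=C(CC=C(C)C)/C1=C/C=C(C)C | intermediate (not isolated)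
18 | 3-hydroxy-5-(methoxymethoxy)-2-[8-(methoxymethoxy)-2,2-dimethyl-5-(3-methylbut-2-enyl)-2H-chromen-6-yl]-7-(3-methylbut-2-enyloxy)-4H-chromen-4-one | COCOc1cc(OCC=C(C)C)cc2oc(-c3cc(OCOC)c4c(c3CC=C(C)C)C=CC(C)(C)O4)c(O)c(=O)c12 | intermediate (not isolated)
19 | 3,7-dihydroxy-5-(methoxymethoxy)-2-[8-(methoxymethoxy)-2,2-dimethyl-5-(3-methylbut-2-enyl)-2H-chromen-6-yl]-8-(2-methylbut-3-en-2-yl)-4H-chromen-4-one | COCOc1cc(O)c(C(C)(C)C=C)c2oc(-c3cc(OCOC)c4c(c3CC=C(C)C)C=CC(C)(C)O4)c(O)c(=O)c12 | intermediate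
20 | broussoflavonol D, 3,5,7-trihydroxy-2-[8-hydroxy-2,2-dimethyl-5-(3-methylbut-2-enyl)-2H-chromen-6-yl]-8-(2-methylbut-3-en-2-yl)-4H-chromen-4-one | C=CC(C)(C)c1c(O)cc(O)c2c(=O)c(O)c(-c3cc(O)c4c(c3CC=C(C)C)C=CC(C)(C)O4)oc12 | target

Total step count: 9
Longest linear sequence: 7 steps (steps 3, 4, 5, 6, 7, 8, 9, from 6)

Steps most likely to fail

Step 8. Two rearrangements with different rates share one thermal window. The prenyl group may migrate to C6 instead of C8, and prolonged heating may isomerise the 1,1-dimethylallyl group next to the new 7-OH (abnormal Claisen) or cyclise it onto that hydroxyl. The fallback sets out from 5 and comes back to the route at 20. It moves the prenyl shift to the acetophenone stage, where the chelated 2-OH fixes the C3–C4 bond and directs the group to C3. Heating 5 in PhNEt2 at 190 °C should give 1-[2,4-dihydroxy-6-(methoxymethoxy)-3-(2-methylbut-3-en-2-yl)phenyl]ethanone F1. MOMCl and DIPEA should protect the non-chelated 4-OH to give 1-[2-hydroxy-4,6-bis(methoxymethoxy)-3-(2-methylbut-3-en-2-yl)phenyl]ethanone F2. Claisen–Schmidt condensation of F2 with 11 (KOH, EtOH) should give the 3'-(1,1-dimethylallyl) chalcone F3, and Algar–Flynn–Oyamada oxidation should give the 8-(1,1-dimethylallyl)-5,7-bis(MOM) flavonol F4. The propargyl ether alone is then rearranged at lower temperature (DMF, 130–140 °C) to the tris-MOM pyranoflavonol F5, which remains the last ring closure. HCl in MeOH should remove the three MOM groups and give 20.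

Step 7. The phenoxide may attack the α-carbon instead of the β-carbon, which diverts material to the aurone; the 6'-alkoxy group and the ortho-prenyl B ring both favour this, and oxidation of the dihydroflavonol may stay incomplete. The fallback sets out from 12 and comes back to the route at 15. It separates epoxidation from ring closure and runs the closure under acid control. Silylation of the 2'-OH (TBSCl, imidazole, DMF) should give the 2'-O-TBS chalcone F6. Nucleophilic epoxidation (t-BuOOH, DBU, CH2Cl2) should give the racemic trans-epoxide F7. TBAF buffered with AcOH should release the 2'-hydroxychalcone epoxide F8, which under PPTS catalysis should open at the benzylic carbon (6-endo, cation stabilised by the para-alkoxy B ring) to give the dihydroflavonol 14, isolated in this variant. Dehydrogenation of 14 with alkaline H2O2 in MeOH should give 15.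

Step 4. The para-phenoxide is a weak nucleophile and the tertiary chloride is hindered, so alkylation may be slow and may spread over both hydroxyls to give regioisomeric and bis-ethers. The fallback sets out from 8 and comes back to the route at 11. It reverses the order of the two O-functionalisations through the dianion, in which the more basic 5-oxide is the more nucleophilic site. NaH (2.2 equiv) in DMSO followed by MOMCl (1.0 equiv) should give 4-hydroxy-5-(methoxymethoxy)-2-(3-methylbut-2-enyl)benzaldehyde F9. The single free 4-OH is then etherified with 9 (K2CO3, KI, CuI, DMF, 50 °C) to give 11.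

Further compounds

F1 | step 8 | 1-[2,4-dihydroxy-6-(methoxymethoxy)-3-(2-methylbut-3-en-2-yl)phenyl]ethanone | CC(=O)c1c(O)c(C(C)(C)C=C)c(O)cc1OCOC
F2 | step 8 | 1-[2-hydroxy-4,6-bis(methoxymethoxy)-3-(2-methylbut-3-en-2-yl)phenyl]ethanone | CC(=O)c1c(O)c(C(C)(C)C=C)c(OCOC)cc1OCOC
F3 | step 8 | (E)-1-[2-hydroxy-4,6-bis(methoxymethoxy)-3-(2-methylbut-3-en-2-yl)phenyl]-3-[5-(methoxymethoxy)-4-(2-methylbut-3-yn-2-yloxy)-2-(3-methylbut-2-enyl)phenyl]prop-2-en-1-one | COCOc1cc(OCOC)c(C(C)(C)C=C)c(O)c1C(=O)/C=C/c1cc(OCOC)c(OC(C)(C)C#C)cc1CC=C(C)C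
F4 | step 8 | 3-hydroxy-5,7-bis(methoxymethoxy)-8-(2-methylbut-3-en-2-yl)-2-[5-(methoxymethoxy)-4-(2-methylbut-3-yn-2-yloxy)-2-(3-methylbut-2-enyl)phenyl]-4H-chromen-4-one | COCOc1cc(OCOC)c(C(C)(C)C=C)c2oc(-c3cc(OCOC)c(OC(C)(C)C#C)cc3CC=C(C)C)c(O)c(=O)c12
F5 | step 8 | 3-hydroxy-5,7-bis(methoxymethoxy)-2-[8-(methoxymethoxy)-2,2-dimethyl-5-(3-methylbut-2-enyl)-2H-chromen-6-yl]-8-(2-methylbut-3-en-2-yl)-4H-chromen-4-one | COCOc1cc(OCOC)c(C(C)(C)C=C)c2oc(-c3cc(OCOC)c4c(c3CC=C(C)C)C=CC(C)(C)O4)c(O)c(=O)c12
F6 | step 7 | (E)-1-[2-(tert-butyldimethylsilyloxy)-6-(methoxymethoxy)-4-(3-methylbut-2-enyloxy)phenyl]-3-[5-(methoxymethoxy)-4-(2-methylbut-3-yn-2-yloxy)-2-(3-methylbut-2-enyl)phenyl]prop-2-en-1-one | CC(C)(C)[Si](C)(C)Oc1cc(OCC=C(C)C)cc(OCOC)c1C(=O)/C=C/c1cc(OCOC)c(OC(C)(C)C#C)cc1CC=C(C)C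
F7 | step 7 | trans-2,3-epoxide of F6 (racemic, one enantiomer drawn) | CC(C)(C)[Si](C)(C)Oc1cc(OCC=C(C)C)cc(OCOC)c1C(=O)[C@H]2O[C@@H]2c2cc(OCOC)c(OC(C)(C)C#C)cc2CC=C(C)C
F8 | step 7 | trans-2,3-epoxide of chalcone 12 with free 2'-OH (racemic, one enantiomer drawn, not isolated) | Oc1cc(OCC=C(C)C)cc(OCOC)c1C(=O)[C@H]2O[C@@H]2c2cc(OCOC)c(OC(C)(C)C#C)cc2CC=C(C)C
F9 | step 4 | 4-hydroxy-5-(methoxymethoxy)-2-(3-methylbut-2-enyl)benzaldehyde | O=Cc1cc(OCOC)c(O)cc1CC=C(C)C
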